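**Retrosynthetic overview**
- The butenolide is made last, by ring contraction of a 6-arylidene-2H-pyran-2,5(6H)-dione: methanol opens the lactone, a benzilic-ester-type 1,2-benzyl shift follows, C6 leaves the ring as CO2Me and C5 becomes the quaternary (R) centre.
- The arylidene-pyrandione comes from a Knoevenagel union of a chromanol aldehyde with a 4-aryl-3-hydroxypyran-2,5-dione (convergent step).
- The pyrandione ring is closed by Dieckmann C-acylation of the glycolate ester of 4-hydroxyphenylpyruvic acid (4-iodophenol + methyl 2-methoxyacrylate, then methyl bromoacetate).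
- The chromanol aldehyde comes from 4-bromophenol + prenal (chromene), Jacobsen epoxidation (sets the S carbinol), hydride opening and formylation.
- Ring order: chroman ring, then pyrandione ring, then butenolide by contraction of the pyrandione.

Assumption: tautomers and rapidly interconverting epimers of non-isolated intermediates are drawn in one representative form, with such labile centres left undefined in the SMILES.

**Step 1**
Reactants: 1 4-bromophenol; 2 3-methylbut-2-enal
Product: 3 6-bromo-2,2-dimethyl-2H-chromene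
Conditions: PhB(OH)2 (1.0 equiv, recovered unchanged), AcOH (cat.), toluene, reflux, Dean–Stark
Reagents that add atoms: none
Why: Boronic-acid-templated ortho-selective condensation of a phenol with an enal followed by ring closure (Knoevenagel-type condensation, then oxa-6π electrocyclisation) is the standard one-step 2H-chromene synthesis; no stereocentre is formed.

**Step 2**
Reactants: 3 6-bromo-2,2-dimethyl-2H-chromene
Product: 4 (3S,4S)-6-bromo-3,4-epoxy-2,2-dimethylchromane
Conditions: (S,S)-Jacobsen Mn(salen)Cl (4 mol%), 4-phenylpyridine N-oxide (20 mol%), aq. NaOCl (pH 11.3), CH2Cl2, 0 °C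
Reagents that add atoms: sodium hypochlorite, [Na+].[O-]Cl
Why: Jacobsen–Katsuki epoxidation works best on 2,2-dimethylchromenes (typically >90% ee), and the (S,S)-catalyst gives the (3S,4S)-epoxide, which fixes the later carbinol centre C3 as S.

**Step 3**
Reactants: 4 (3S,4S)-6-bromo-3,4-epoxy-2,2-dimethylchromane
Product: 5 (3S)-6-bromo-2,2-dimethylchroman-3-ol
Conditions: LiAlH4, THF, 0 °C to rt; aq. NaOH work-up
Reagents that add atoms: none
Why: SN2 hydride opening of the epoxide occurs at benzylic C4 (C3 is shielded by the gem-dimethyl carbon), so the C3–O bond is untouched and C3 stays S; the aryl bromide is inert at this temperature.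

**Step 4**
Reactants: 5 (3S)-6-bromo-2,2-dimethylchroman-3-ol
Product: 6 (3S)-3-hydroxy-2,2-dimethylchromane-6-carbaldehyde
Conditions: n-BuLi (2.2 equiv), THF, −78 °C; DMF, −78 to 0 °C; aq. HCl
Reagents that add atoms: N,N-dimethylformamide, CN(C)C=O
Why: Bromine–lithium exchange on the lithium alkoxide followed by Bouveault formylation with DMF; the stereocentre is not involved.

**Step 5**
Reactants: 7 4-iodophenol; 8 methyl 2-methoxyacrylate
Product: 9 methyl (2Z)-3-(4-hydroxyphenyl)-2-methoxyprop-2-enoate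
Conditions: Pd(OAc)2 (3 mol%), Bu4NCl, NaHCO3, DMF, 80 °C
Reagents that add atoms: none
Why: Mizoroki–Heck arylation (Jeffery conditions) of the 1,1-disubstituted acrylate at its CH2 terminus tolerates the free phenol and gives the Z enol ether of the arylpyruvate.

**Step 6**
Reactants: 9 methyl (2Z)-3-(4-hydroxyphenyl)-2-methoxyprop-2-enoate
Product: 10 3-(4-hydroxyphenyl)-2-oxopropanoic acid
Conditions: 3 M HCl, AcOH, 90 °C
Reagents that add atoms: water, O
Why: Acid hydrolysis of the enol ether and of the ester unmasks the α-keto acid.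

**Step 7**
Reactants: 10 3-(4-hydroxyphenyl)-2-oxopropanoic acid; 11 methyl bromoacetate
Product: 12 2-methoxy-2-oxoethyl 3-(4-hydroxyphenyl)-2-oxopropanoate
Conditions: KHCO3 (1.05 equiv), DMF, 0 °C to rt
Reagents that add atoms: none
Why: SN2 O-alkylation of the carboxylate; with one equivalent of bicarbonate only the carboxylic acid (pKa about 2.5) is ionised, so the phenol is not alkylated.

**Step 8**
Reactants: 12 2-methoxy-2-oxoethyl 3-(4-hydroxyphenyl)-2-oxopropanoate
Product: 13 3-hydroxy-4-(4-hydroxyphenyl)-2H-pyran-2,5(6H)-dione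
Conditions: LiHMDS (3.0 equiv), THF, −78 to 20 °C; aq. HCl
Reagents that add atoms: none
Why: Dieckmann-type intramolecular C-acylation (6-exo-trig) of the benzylic enolate on the glycolate ester, the vinylogous counterpart of the tetronic acid synthesis, is driven by formation of the stabilised enolate of the cyclic vinylogous acid.

**Step 9**
Reactants: 13 3-hydroxy-4-(4-hydroxyphenyl)-2H-pyran-2,5(6H)-dione; 6 (3S)-3-hydroxy-2,2-dimethylchromane-6-carbaldehyde
Product: 14 (6Z)-3-hydroxy-6-{[(3S)-3-hydroxy-2,2-dimethylchroman-6-yl]methylidene}-4-(4-hydroxyphenyl)-2H-pyran-2,5(6H)-dione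
Conditions: ethylenediammonium diacetate (10 mol%), THF/toluene, 4 Å MS, 50 °C (no alcohol solvent)
Reagents that add atoms: none
Why: Knoevenagel condensation at the O–CH2–C=O methylene C6 is driven by water removal and extended conjugation to the Z-arylidene; the alkene geometry is irrelevant later because this carbon becomes CH2.

**Step 10**
Reactants: 14 (6Z)-3-hydroxy-6-{[(3S)-3-hydroxy-2,2-dimethylchroman-6-yl]methylidene}-4-(4-hydroxyphenyl)-2H-pyran-2,5(6H)-dione
Product: 19 butyrolactone V, via diketo ester 15 (not isolated), via hydroxyfuranone 16 (not isolated), via enol lactone 17 (not isolated), via hydroxy keto diester 18 (not isolated)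
Conditions: Sc(OTf)3 (10 mol%), chiral N,N′-dioxide ligand (L-PiPr2 type, 11 mol%; the ligand enantiomer that gives the R lactone), MeOH (5 equiv), CH2Cl2, 30 °C
Reagents that add atoms: methanol, CO
Why: Proposed new method: methanol opens the enol-lactone carbonyl C2 of 14 to the 1,2-diketone 15, which closes to the 2-hydroxyfuran-3(2H)-one 16 whose hemiketal epimers interconvert through 15; the chiral Sc(III) complex chelates the α-ketol unit (OH and C=O) and lets only the (S)-hemiketal undergo the suprafacial 1,2-benzyl shift to the ketone carbon (dynamic kinetic resolution), giving the (R)-enol lactone 17, whose carbinol configuration is retained when methanol opens it to 18 and the tertiary hydroxyl closes onto the α-keto ester to give 19, so the six-membered ring contracts, the former C6 is extruded as CO2Me and the former ketone carbon C5 becomes the (R) quaternary centre while the chroman centre is untouched; closest known reaction type: benzilic ester rearrangement of 1,2-diketones and chiral-Lewis-acid-catalysed enantioselective α-ketol (acyloin) rearrangement.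

**Compound list**
1 | 4-bromophenol | Oc1ccc(Br)cc1 | starting material
2 | 3-methylbut-2-enal | CC(C)=CC=O | starting material
3 | 6-bromo-2,2-dimethyl-2H-chromene | CC1(C)C=Cc2cc(Br)ccc2O1 | intermediate
4 | (3S,4S)-6-bromo-3,4-epoxy-2,2-dimethylchromane | CC1(C)Oc2ccc(Br)cc2[C@@H]3O[C@H]13 | intermediate
5 | (3S)-6-bromo-2,2-dimethylchroman-3-ol | CC1(C)Oc2ccc(Br)cc2C[C@@H]1O | intermediate
6 | (3S)-3-hydroxy-2,2-dimethylchromane-6-carbaldehyde | CC1(C)Oc2ccc(C=O)cc2C[C@@H]1O | intermediate
7 | 4-iodophenol | Oc1ccc(I)cc1 | starting material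
8 | methyl 2-methoxyacrylate | C=C(OC)C(=O)OC | starting material
9 | methyl (2Z)-3-(4-hydroxyphenyl)-2-methoxyprop-2-enoate | COC(=O)/C(OC)=C/c1ccc(O)cc1 | intermediate
10 | 3-(4-hydroxyphenyl)-2-oxopropanoic acid | OC(=O)C(=O)Cc1ccc(O)cc1 | intermediate
11 | methyl bromoacetate | COC(=O)CBr | starting material
12 | 2-methoxy-2-oxoethyl 3-(4-hydroxyphenyl)-2-oxopropanoate | COC(=O)COC(=O)C(=O)Cc1ccc(O)cc1 | intermediate
13 | 3-hydroxy-4-(4-hydroxyphenyl)-2H-pyran-2,5(6H)-dione (tautomer: 3,5-dihydroxy-2-pyranone) | O=C1OCC(=O)C(c2ccc(O)cc2)=C1O | intermediate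
14 | (6Z)-3-hydroxy-6-{[(3S)-3-hydroxy-2,2-dimethylchroman-6-yl]methylidene}-4-(4-hydroxyphenyl)-2H-pyran-2,5(6H)-dione | O=C1O/C(=C\c2ccc3OC(C)(C)[C@@H](O)Cc3c2)C(=O)C(c2ccc(O)cc2)=C1O | intermediate
15 | methyl (2E)-2-hydroxy-6-[(3S)-3-hydroxy-2,2-dimethylchroman-6-yl]-3-(4-hydroxyphenyl)-4,5-dioxohex-2-enoate | COC(=O)/C(O)=C(\C(=O)C(=O)Cc1ccc2OC(C)(C)[C@@H](O)Cc2c1)c1ccc(O)cc1 | intermediate
16 | methyl 5-hydroxy-5-{[(3S)-3-hydroxy-2,2-dimethylchroman-6-yl]methyl}-3-(4-hydroxyphenyl)-4-oxo-4,5-dihydrofuran-2-carboxylate (interconverting C5 epimers) | COC(=O)C1=C(c2ccc(O)cc2)C(=O)C(O)(Cc2ccc3OC(C)(C)[C@@H](O)Cc3c2)O1 | intermediate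
17 | methyl (4R)-4-hydroxy-4-{[(3S)-3-hydroxy-2,2-dimethylchroman-6-yl]methyl}-3-(4-hydroxyphenyl)-5-oxo-4,5-dihydrofuran-2-carboxylate | COC(=O)C1=C(c2ccc(O)cc2)[C@](O)(Cc2ccc3OC(C)(C)[C@@H](O)Cc3c2)C(=O)O1 | intermediate
18 | dimethyl (2R)-2-hydroxy-2-{[(3S)-3-hydroxy-2,2-dimethylchroman-6-yl]methyl}-3-(4-hydroxyphenyl)-4-oxopentanedioate (C3 epimers, enolisable) | COC(=O)C(=O)C(c1ccc(O)cc1)[C@](O)(Cc1ccc2OC(C)(C)[C@@H](O)Cc2c1)C(=O)OC | intermediate
19 | butyrolactone V | COC(=O)[C@]1(Cc2ccc3c(c2)C[C@H](O)C(C)(C)O3)OC(=O)C(O)=C1c1ccc(O)cc1 | target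

**Step count and risks**
Total steps: 10. Longest linear sequence: 6 (steps 1–4, 9, 10; the branch 5–8, 9, 10 is equally long).

Steps most likely to fail:

Step 10 (the new ring contraction). Risks are retro-Claisen cleavage of 15 to two arylpyruvates, binding of the product enol to the catalyst, and modest enantiocontrol. Any C5 epimer is a diastereomer of 19 and separable. The fallback uses known chemistry, sets out from 6 and 10 and comes back at 19. Erlenmeyer condensation of 6 with N-acetylglycine (Ac2O, NaOAc) gives the O-acetylated azlactone F1. Hot 3 M HCl hydrolyses it to the arylpyruvic acid F2, which is esterified (MeOH, cat. H2SO4) to methyl arylpyruvate F3. Acid 10 is esterified in the same way to methyl 4-hydroxyphenylpyruvate F4 and silylated (TBSOTf, Et3N) to the bis-TBS enol silane F5. A Cu(II)–tert-butyl-bis(oxazoline)-catalysed Mukaiyama aldol addition of F5 to the chelating α-keto ester F3 (the established enol silane/pyruvate aldol) gives the silylated adduct F6. HF·pyridine then removes both silyl groups and the tertiary alcohol lactonises onto the α-keto ester to give 19.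

Step 8 (six-ring Dieckmann closure). Risks are O-acylation or cleavage of the activated α-keto ester. The fallback sets out from 9 and comes back at 13. DIBAL-H reduces 9 to the allylic alcohol F7, and dilute HCl hydrolyses its enol ether to the hydroxy ketone F8. Claisen condensation of F8 with dimethyl oxalate (NaOMe, MeOH) at the benzylic CH2, followed by lactonisation of the primary hydroxyl onto the new oxalyl ester, gives 13. The ring is thus closed by lactonisation after an intermolecular oxalate Claisen instead of by C-acylation.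

Step 9 (Knoevenagel on the pyrandione). Risks are Michael addition of a second molecule of 13 and opening of the lactone by the amine catalyst. The fallback sets out from 13 and 6 and comes back at 14. 13 is persilylated (TMSCl, Et3N) to the tris-TMS pyranone F9. BF3·OEt2 then mediates a Mukaiyama-type aldol addition of its C6 to 6, giving the carbinol F10 after aqueous work-up. F10 is dehydrated (cat. TsOH, toluene) to 14.

**Further compounds**
F1 | step 10 | (4Z)-4-{[(3S)-3-acetoxy-2,2-dimethylchroman-6-yl]methylidene}-2-methyl-1,3-oxazol-5(4H)-one | CC1=N/C(=C\c2ccc3OC(C)(C)[C@@H](OC(C)=O)Cc3c2)C(=O)O1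
F2 | step 10 | 3-[(3S)-3-hydroxy-2,2-dimethylchroman-6-yl]-2-oxopropanoic acid | OC(=O)C(=O)Cc1ccc2OC(C)(C)[C@@H](O)Cc2c1
F3 | step 10 | methyl 3-[(3S)-3-hydroxy-2,2-dimethylchroman-6-yl]-2-oxopropanoate | COC(=O)C(=O)Cc1ccc2OC(C)(C)[C@@H](O)Cc2c1
F4 | step 10 | methyl 3-(4-hydroxyphenyl)-2-oxopropanoate | COC(=O)C(=O)Cc1ccc(O)cc1
F5 | step 10 | methyl (2Z)-2-[(tert-butyldimethylsilyl)oxy]-3-{4-[(tert-butyldimethylsilyl)oxy]phenyl}prop-2-enoate | COC(=O)/C(O[Si](C)(C)C(C)(C)C)=C/c1ccc(O[Si](C)(C)C(C)(C)C)cc1
F6 | step 10 | dimethyl (2R)-2-[(tert-butyldimethylsilyl)oxy]-3-{4-[(tert-butyldimethylsilyl)oxy]phenyl}-2-{[(3S)-3-hydroxy-2,2-dimethylchroman-6-yl]methyl}-4-oxopentanedioate | COC(=O)C(=O)C(c1ccc(O[Si](C)(C)C(C)(C)C)cc1)[C@](O[Si](C)(C)C(C)(C)C)(Cc1ccc2OC(C)(C)[C@@H](O)Cc2c1)C(=O)OC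
F7 | step 8 | (2Z)-3-(4-hydroxyphenyl)-2-methoxyprop-2-en-1-ol | OC/C(OC)=C/c1ccc(O)cc1
F8 | step 8 | 1-hydroxy-3-(4-hydroxyphenyl)propan-2-one | OCC(=O)Cc1ccc(O)cc1
F9 | step 9 | 3,5-bis(trimethylsilyloxy)-4-[4-(trimethylsilyloxy)phenyl]-2H-pyran-2-one | O=C1OC=C(O[Si](C)(C)C)C(c2ccc(O[Si](C)(C)C)cc2)=C1O[Si](C)(C)C
F10 | step 9 | 3,5-dihydroxy-6-{hydroxy[(3S)-3-hydroxy-2,2-dimethylchroman-6-yl]methyl}-4-(4-hydroxyphenyl)-2H-pyran-2-one | O=C1OC(C(O)c2ccc3OC(C)(C)[C@@H](O)Cc3c2)=C(O)C(c2ccc(O)cc2)=C1O
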